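# Proposed total synthesis of CNP0227299.2 (compound 36) by anionic oxy-Cope ring expansion

## The problem

Compound 36 is a ten-membered carbocycle trans-fused to an α-methylene-γ-butyrolactone. Locants used throughout: C1 (enone CH), C2 (ketone), C3 (CH2), C4 (CHMe), C5 (CH–O-acyl), C6 (CHOH), C7 and C8 (lactone fusion, C8 carrying the ring oxygen), C9 (CH2), C10 (alkene CMe), and C11 (α-carbon), C12 (carbonyl), C13 (methylene) for the lactone.

- **Ring.** Direct closure of a ten-membered ring is penalised by entropy and transannular strain. The ring also contains a cis-trisubstituted enone (C1=C10) that neither a macrocyclisation nor an elimination would deliver reliably.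
- **Stereocentres.** C4–C8 are five contiguous centres (4S,5R,6R,7R,8R), and the ester carries two more (2S,3S). C4 and C5 are syn and can be set together. C8 can direct C7 through a tether on its oxygen, and the C7 bond formation can carry C6 with it.
- **Oxygen differentiation.** C5 and C6 bear neighbouring secondary oxygens, of which only C5 is acylated, so the two must be told apart by the order in which they appear.
- **Fragile groups.** The α-methylene lactone is a Michael acceptor, the epoxy ester is sensitive to acid and nucleophiles, the Z-enone can be γ-deprotonated, and a vicinal hydroxy ester can undergo acyl migration. Strong bases and nucleophiles therefore belong to the early part of the route.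
- **Enabling feature.** The C2 ketone has the cis C1=C10 alkene on one side and the C3–C4(Me)–C5(O) unit on the other. Drawing a bond from C2 to C7 turns the carbocycle into a cyclohex-2-enol that carries a propenyl group on the carbinol carbon and a 2-oxyvinyl group on the neighbouring carbon, which is an oxy-Cope substrate.

## Retrosynthesis

**Lactone oxidation level (36 ← 35 ← 34).** The lactone carbonyl is taken back to lactol 35 and its methyl acetal 34, which already carries the exocyclic methylene. This avoids an enolate methylenation, which the more acidic C2 enone would not survive. The forward steps only need to hydrolyse an allylic acetal and oxidise an allylic lactol while leaving the C6 hydroxyl alone.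

**C7–C11 and C6–O (34 ← 32 ← 30 + 31).** Both bonds are cut at once. A vinyl radical tethered to O8 as an iodoallyl acetal (32, from alcohol 30 and methoxyallene 31) adds to C7, and oxygen captures the C6 radical. Epoxide opening by a tethered enolate would add carbon and oxygen anti across the E-alkene, whereas the target needs syn addition, which the radical sequence gives. The forward reaction must cyclise faster than the vinyl radical is intercepted and must take up oxygen on the outer face.

**Ester (30 ← 29 ← 23 + 27).** The C5–O acyl bond is cut before the C6 oxygen exists, so no selection between two secondary hydroxyls is needed. Acid 27 comes from methyl angelate 24 through alcohol 25 and epoxy alcohol 26, with reagent control that is independent of the macrocycle.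

**Protecting groups (23 ← 22).** Compound 22 carries a p-methoxybenzyl ether on O5 and a silyl ether on O8. These are removed in that order by an oxidant and by fluoride, neither of which touches the enone or the E-alkene.

**Key disconnection (22 ← 19).** The C4–C5 bond is cut and the C2–C7 bond restored, contracting the ten-membered ring to cyclohexenol 19. Compared with any direct ring closure, this inherits the cis C1=C10 alkene from a six-membered ring and sets C4 and C5 in one event. It requires a trans-dialkenyl arrangement and E geometry in both side chains.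

**E-enol ether (19 ← 18 ← 16 + 17 ← 15).** The enol ether C5–O bond is cut to E-vinyl iodide 18, and the C5=C6 bond to aldehyde 16 and iodoform 17. Enolisation of an aldehyde usually favours the Z-enol derivative, and Z geometry would invert C5. The geometry is therefore fixed by an E-selective olefination and kept by a stereoretentive C–O coupling. An alkyl enol ether, unlike a silyl enol ether, cannot pass its O-substituent to the alkoxide in the key step.

**Side chains on the ring (15 ← 12 + 13; 12 ← 9 + 10).** The C2–C3 bond is cut to enone 12 and E-bromopropene 13, and the C6–C7 bond to enone 9 and formaldehyde 10. Both additions are steered by the C8 substituent: the aldol occurs anti to it, and the alkenyl addition anti to the new C7 group.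

**Enone (9 ← 8 ← 6 + 7; 6 ← 5 ← 4 ← 1 + 2).** The C1=C10 bond is cut by ring-closing metathesis of dienone 8. Compound 8 is assembled from vinylmagnesium bromide 7 and amide 6, which is made via silyl ether 5 from hydroxy ester 4. The C9–C10 bond of 4 leads back to chlorohydrin 1 and isopropenylmagnesium bromide 2. C8 comes from a commercial chiral building block, so no resolution is needed.

## Roads not taken

**Alternative 1:** nitrile oxide cycloaddition.
- *Cut and key step.* The C1–C2 bond is cut, with a temporary O–C10 bond. Oxidation of aldoxime A1 with NaOCl and intramolecular nitrile oxide–alkene cycloaddition would close the carbocycle as bridged isoxazoline A2.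
- *Merits.* All five ring stereocentres and the lactone ring are in place before the ring closes and rest on acyclic, reagent-controlled chemistry. The oxidant is mild.
- *Weak points.* Ten-membered ring closure by a dipolar cycloaddition competes with dimerisation of the dipole and depends on how the chain folds. The isoxazoline must then be opened reductively and dehydrated to the cis C1=C10 enone, which is a regio- and stereochemical question left open. A1 requires a long linear sequence.
- *Comparison.* This road is better in one respect: C6 and C7 do not depend on a late radical event in a medium ring. The chosen plan sets against this that no macrocyclisation is needed, the cis alkene is inherited, and the route to the ring is shorter.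

**Alternative 2:** pinacol macrocyclisation.
- *Cut and key step.* The C5–C6 bond is cut. SmI2 would couple the two aldehydes of A3 to diol A4, forming the ring and both carbinols.
- *Merits.* It is the most convergent road and would be the shortest if selective.
- *Weak points.* Two new stereocentres depend only on the conformation of the cyclising chain, and four diastereomers are possible. Both aldehydes have epimerisable α-centres (C4 and C7). A4 carries two similar secondary hydroxyls, of which only O5 may be acylated.
- *Comparison.* The chosen plan is less convergent, but it delivers O5 and O6 at different times and relays C4/C5 from existing stereocentres through an ordered transition state.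

**Alternative 3:** methylenation–Claisen ring expansion.
- *Cut and key step.* The C3–C4 bond is cut. Methylenation of eight-membered lactone A5 with Cp2TiMe2 and in-situ [3,3] shift would give ten-membered enone A6.
- *Merits.* Like the chosen plan, it is a ring expansion, keeps the cis C1=C10 alkene and forms the C2 ketone directly. A6 already carries the C11–C13 carbons on C7, so no late C–C bond at C7 is needed, which is a real advantage.
- *Weak points.* A5 is itself a medium ring that must be closed. Methylenation of a conjugated lactone is slow. Only C4 is set in the key step. The cis C5=C6 alkene of A6 must then be dioxygenated anti with face control, and the two new hydroxyls must be differentiated.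
- *Comparison.* The chosen plan sets the C5 oxygen and its configuration in the key step and starts from a simple cyclohexenol. It pays for this with the late radical step.

Key step: step 11

Remarks on the chemistry:
- The acetal carbon C12 in 32–35 is formed as a mixture of both configurations. It is left undefined because it becomes the lactone carbonyl.
- The tartrate enantiomer in step 14 is chosen so that oxygen is delivered to the face that gives the (2R,3S) epoxy alcohol. This assignment rests on the usual sense of the reaction and should be confirmed on the product.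
- Hydroxy ketones 23 and 30 may rest partly as transannular hemiketals. Steps 16 and 18 are expected to draw on the open forms.

## Route

Step 1
Reactants: 1 ethyl (3S)-4-chloro-3-hydroxybutanoate; 2 isopropenylmagnesium bromide
Product: 4 ethyl (3R)-3-hydroxy-5-methylhex-5-enoate, via epoxy ester 3 (not isolated)
Conditions: 2 (3 equiv), CuI (10 mol%), THF, −40 to 0 °C; aq NH4Cl
Reagents that add atoms: none
Why: The first equivalent of Grignard reagent deprotonates the chlorohydrin, whose alkoxide closes to terminal epoxide 3; copper-catalysed Grignard opening at the CH2 terminus then attaches C9–C10 without touching the carbinol centre (the descriptor changes by priority only), and the ester survives at low temperature.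

Step 2
Reactants: 4 ethyl (3R)-3-hydroxy-5-methylhex-5-enoate
Product: 5 ethyl (3R)-3-[(tert-butyldimethylsilyl)oxy]-5-methylhex-5-enoate
Conditions: TBSCl, imidazole, DMF, rt
Reagents that add atoms: tert-butyldimethylsilyl chloride, CC(C)(C)[Si](C)(C)Cl
Why: Standard silylation of a secondary alcohol; the silyl ether is chosen for O8 because it withstands organometallic reagents, enolate formation, KH and DDQ and is removed late by fluoride.

Step 3
Reactants: 5 ethyl (3R)-3-[(tert-butyldimethylsilyl)oxy]-5-methylhex-5-enoate
Product: 6 (3R)-3-[(tert-butyldimethylsilyl)oxy]-N-methoxy-N,5-dimethylhex-5-enamide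
Conditions: MeNH(OMe)·HCl, i-PrMgCl, THF, −20 °C
Reagents that add atoms: N,O-dimethylhydroxylamine hydrochloride, CNOC.Cl
Why: Aminolysis of the ester by the magnesium amide of N,O-dimethylhydroxylamine is a routine ester-to-amide conversion and is faster than β-elimination at this temperature.

Step 4
Reactants: 6 (3R)-3-[(tert-butyldimethylsilyl)oxy]-N-methoxy-N,5-dimethylhex-5-enamide; 7 vinylmagnesium bromide
Product: 8 (5R)-5-[(tert-butyldimethylsilyl)oxy]-7-methylocta-1,7-dien-3-one
Conditions: 7, THF, 0 °C; inverse quench into cold aq HCl
Reagents that add atoms: none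
Why: Grignard addition to an N-methoxy-N-methylamide stops at the chelated tetrahedral intermediate and gives the vinyl ketone on hydrolysis; the cold acidic quench keeps the released hydroxylamine from adding to the enone.

Step 5
Reactants: 8 (5R)-5-[(tert-butyldimethylsilyl)oxy]-7-methylocta-1,7-dien-3-one
Product: 9 (5R)-5-[(tert-butyldimethylsilyl)oxy]-3-methylcyclohex-2-en-1-one
Conditions: second-generation Grubbs catalyst (5 mol%), CH2Cl2, 40 °C
Reagents that add atoms: none
Why: Ring-closing metathesis of a vinyl ketone with a 1,1-disubstituted alkene is a known way to 3-methylcyclohexenones; it forms the cis C1=C10 alkene inside a six-membered ring under neutral conditions that cannot eliminate the β-silyloxy group.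

Step 6
Reactants: 9 (5R)-5-[(tert-butyldimethylsilyl)oxy]-3-methylcyclohex-2-en-1-one; 10 formaldehyde (monomer cracked from paraformaldehyde)
Product: 12 (5R,6S)-5-[(tert-butyldimethylsilyl)oxy]-6-(hydroxymethyl)-3-methylcyclohex-2-en-1-one, via lithium dienolate 11 (not isolated)
Conditions: LiN(iPr)2, THF, −78 °C; CH2O (gas), −78 °C; aq NH4Cl
Reagents that add atoms: none
Why: Kinetic deprotonation at the α'-carbon (C7) and aldol addition to formaldehyde; the electrophile enters anti to the neighbouring silyloxy group, giving the trans (diequatorial) product, which is also the thermodynamically preferred epimer at this enolisable centre.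

Step 7
Reactants: 12 (5R,6S)-5-[(tert-butyldimethylsilyl)oxy]-6-(hydroxymethyl)-3-methylcyclohex-2-en-1-one; 13 (E)-1-bromoprop-1-ene
Product: 15 (1R,5R,6S)-5-[(tert-butyldimethylsilyl)oxy]-6-(hydroxymethyl)-3-methyl-1-[(E)-prop-1-enyl]cyclohex-2-en-1-ol, via (E)-prop-1-enyllithium 14 (not isolated)
Conditions: 13, t-BuLi, Et2O, −78 °C; then 12 (3 equiv of 14), THF, −78 °C; aq NH4Cl
Reagents that add atoms: none
Why: Bromine–lithium exchange keeps the E geometry; one equivalent is consumed by the hydroxyl, and 1,2-addition to the enone carbonyl should occur from the face anti to the C7 substituent (equatorial approach, reinforced by the lithium alkoxide of the hydroxymethyl group), placing propenyl trans to the C7 side chain and the new hydroxyl cis to it, as in additions of alkenyl metals to 2-substituted cyclohexanones.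

Step 8
Reactants: 15 (1R,5R,6S)-5-[(tert-butyldimethylsilyl)oxy]-6-(hydroxymethyl)-3-methyl-1-[(E)-prop-1-enyl]cyclohex-2-en-1-ol
Product: 16 (1S,2R,6R)-6-[(tert-butyldimethylsilyl)oxy]-2-hydroxy-4-methyl-2-[(E)-prop-1-enyl]cyclohex-3-ene-1-carbaldehyde
Conditions: TEMPO (cat.), PhI(OAc)2, CH2Cl2, rt
Reagents that add atoms: none
Why: Oxoammonium oxidation is selective for the primary alcohol and leaves the tertiary one; the non-basic medium should spare the C7 stereocentre and avoid retro-aldol opening.

Step 9
Reactants: 16 (1S,2R,6R)-6-[(tert-butyldimethylsilyl)oxy]-2-hydroxy-4-methyl-2-[(E)-prop-1-enyl]cyclohex-3-ene-1-carbaldehyde; 17 iodoform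
Product: 18 (1R,5R,6S)-5-[(tert-butyldimethylsilyl)oxy]-6-[(E)-2-iodoethenyl]-3-methyl-1-[(E)-prop-1-enyl]cyclohex-2-en-1-ol
Conditions: CrCl2, 17, THF/dioxane, 0 °C to rt
Reagents that add atoms: none
Why: Takai olefination: the geminal dichromium reagent from iodoform adds to the aldehyde and eliminates to the E-vinyl iodide, supplying C5 with the geometry the key step needs; free hydroxyls are tolerated.

Step 10
Reactants: 18 (1R,5R,6S)-5-[(tert-butyldimethylsilyl)oxy]-6-[(E)-2-iodoethenyl]-3-methyl-1-[(E)-prop-1-enyl]cyclohex-2-en-1-ol
Product: 19 (1R,5R,6S)-5-[(tert-butyldimethylsilyl)oxy]-6-[(E)-2-(4-methoxybenzyloxy)ethenyl]-3-methyl-1-[(E)-prop-1-enyl]cyclohex-2-en-1-ol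
Conditions: CuI (10 mol%), 3,4,7,8-tetramethyl-1,10-phenanthroline (20 mol%), Cs2CO3, 4-methoxybenzyl alcohol, toluene, 80 °C
Reagents that add atoms: 4-methoxybenzyl alcohol, COc1ccc(CO)cc1
Why: Copper-catalysed Ullmann-type C–O coupling of a vinyl iodide with a primary alcohol proceeds with retention of alkene geometry; the hindered tertiary alcohol should not compete, and carbonate is too weak a base to start the rearrangement.

Step 11
Reactants: 19 (1R,5R,6S)-5-[(tert-butyldimethylsilyl)oxy]-6-[(E)-2-(4-methoxybenzyloxy)ethenyl]-3-methyl-1-[(E)-prop-1-enyl]cyclohex-2-en-1-ol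
Product: 22 (2Z,5R,6E,8R,9S)-5-[(tert-butyldimethylsilyl)oxy]-8-(4-methoxybenzyloxy)-3,9-dimethylcyclodeca-2,6-dien-1-one, via potassium alkoxide 20 (not isolated), via potassium enolate 21 (not isolated)
Conditions: KH, 18-crown-6, THF, 0 °C to rt; aq NH4Cl, −78 °C
Reagents that add atoms: none
Why: Potassium hydride with 18-crown-6 gives the free alkoxide 20, whose charge weakens the adjacent C2–C7 bond so that the 1,5-diene C4=C3–C2–C7–C6=C5 undergoes a [3,3] shift near room temperature (anionic oxy-Cope rearrangement, closest precedent 1,2-divinylcyclohexanols to cyclodec-5-enones). No ring is closed by end-to-end attack: the six-membered ring is enlarged by four atoms in one concerted step, so the cis C1=C10 alkene is carried over unchanged. The trans-dialkenyl substrate can reach only the chair in which the C2–C1 and C7–C8 ring bonds are both equatorial, which makes the new C6=C7 alkene E; the boat through the ring alkene would need the C7 side chain axial and is disfavoured. C4 is set by the E-propenyl group, which holds its methyl equatorial; C5 is set by the E-enol ether, which holds the alkoxy group equatorial; the sense of both follows from the C2/C7 configuration, giving 9S and 8R (C4 and C5 syn). Enolate 21 is protonated at C3 on cold quench to the conjugated Z-enone without creating a stereocentre. The step needs the sigmatropic path to outrun base-mediated side reactions; the alkyl enol ether cannot transfer its O-substituent to the alkoxide, and the equatorial O8 silyl ether is remote from it.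

Step 12
Reactants: 22 (2Z,5R,6E,8R,9S)-5-[(tert-butyldimethylsilyl)oxy]-8-(4-methoxybenzyloxy)-3,9-dimethylcyclodeca-2,6-dien-1-one
Product: 23 (2Z,5R,6E,8R,9S)-5-[(tert-butyldimethylsilyl)oxy]-8-hydroxy-3,9-dimethylcyclodeca-2,6-dien-1-one
Conditions: DDQ, CH2Cl2/pH 7 buffer, 0 °C
Reagents that add atoms: none
Why: Oxidative cleavage of the p-methoxybenzyl ether by DDQ (hydride abstraction and hydrolysis of the oxocarbenium ion) frees O5 while the silyl ether, enone and E-alkene are untouched.

Step 13
Reactants: 24 methyl angelate (methyl (Z)-2-methylbut-2-enoate)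
Product: 25 (Z)-2-methylbut-2-en-1-ol
Conditions: i-Bu2AlH, CH2Cl2, −78 to 0 °C; Rochelle salt
Reagents that add atoms: none
Why: Hydride reduction of the conjugated ester to the allylic alcohol at low temperature keeps the Z geometry.

Step 14
Reactants: 25 (Z)-2-methylbut-2-en-1-ol
Product: 26 [(2R,3S)-2,3-dimethyloxiran-2-yl]methanol
Conditions: Ti(OiPr)4 (cat.), D-(−)-diethyl tartrate (cat.), t-BuOOH, 4 Å molecular sieves, CH2Cl2, −20 °C
Reagents that add atoms: tert-butyl hydroperoxide, CC(C)(C)OO
Why: Sharpless asymmetric epoxidation of an allylic alcohol; the tartrate fixes the face of oxygen delivery (both epoxide centres), and the cis relation of CH2OH and the C3 methyl follows from the Z-alkene.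

Step 15
Reactants: 26 [(2R,3S)-2,3-dimethyloxiran-2-yl]methanol
Product: 27 (2S,3S)-2,3-dimethyloxirane-2-carboxylic acid
Conditions: RuCl3 (cat.), NaIO4, MeCN/EtOAc/H2O, rt
Reagents that add atoms: sodium periodate, [Na+].[O-][I](=O)(=O)=O; water, O
Why: Catalytic ruthenium tetroxide oxidation takes the primary alcohol to the acid without opening the epoxide; the C2 descriptor changes by priority only.

Step 16
Reactants: 23 (2Z,5R,6E,8R,9S)-5-[(tert-butyldimethylsilyl)oxy]-8-hydroxy-3,9-dimethylcyclodeca-2,6-dien-1-one; 27 (2S,3S)-2,3-dimethyloxirane-2-carboxylic acid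
Product: 29 (2Z,5R,6E,8R,9S)-5-[(tert-butyldimethylsilyl)oxy]-3,9-dimethyl-1-oxocyclodeca-2,6-dien-8-yl (2S,3S)-2,3-dimethyloxirane-2-carboxylate, via mixed anhydride 28 (not isolated)
Conditions: 27, 2,4,6-trichlorobenzoyl chloride, Et3N, THF, rt; then 23, DMAP, toluene, rt
Reagents that add atoms: none
Why: Yamaguchi esterification through mixed anhydride 28 acylates the hindered secondary allylic alcohol with retention at C5; done now, it removes any need to tell O5 from O6 later.

Step 17
Reactants: 29 (2Z,5R,6E,8R,9S)-5-[(tert-butyldimethylsilyl)oxy]-3,9-dimethyl-1-oxocyclodeca-2,6-dien-8-yl (2S,3S)-2,3-dimethyloxirane-2-carboxylate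
Product: 30 (2Z,5R,6E,8R,9S)-5-hydroxy-3,9-dimethyl-1-oxocyclodeca-2,6-dien-8-yl (2S,3S)-2,3-dimethyloxirane-2-carboxylate
Conditions: HF·pyridine, pyridine, THF, 0 °C to rt
Reagents that add atoms: none
Why: Buffered fluoride desilylation frees O8; the electron-poor glycidic ester epoxide and the enone should tolerate these conditions.

Step 18
Reactants: 30 (2Z,5R,6E,8R,9S)-5-hydroxy-3,9-dimethyl-1-oxocyclodeca-2,6-dien-8-yl (2S,3S)-2,3-dimethyloxirane-2-carboxylate; 31 methoxyallene
Product: 32 O8 (2-iodoprop-2-enyl) methyl acetal of 30, namely the C8–O–CH(OMe)–C(I)=CH2 mixed acetal as both acetal epimers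
Conditions: N-iodosuccinimide, 31, CH2Cl2, −40 to 0 °C
Reagents that add atoms: N-iodosuccinimide, O=C1CCC(=O)N1I
Why: Haloacetalisation as used to prepare Ueno–Stork substrates: iodonium attacks the central allene carbon, and the resulting oxocarbenium ion is trapped by the C8 hydroxyl; the electron-rich allene should react well before the ring alkenes.

Step 19
Reactants: 32 O8 (2-iodoprop-2-enyl) methyl acetal of 30
Product: 34 methyl lactol ether of the trans-fused bicycle (C12 acetal; C11=C13 methylene; 6R hydroxyl; 5R epoxyangelate), via C6 hydroperoxide 33 (not isolated)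
Conditions: Bu3SnH (slow addition), Et3B (cat.), dry air, toluene, 0 °C to rt; then PPh3
Reagents that add atoms: dioxygen, O=O
Why: Iodine abstraction gives the C11 vinyl radical, which closes 5-exo-trig onto C7 from the face of the C8–O bond (H8 eclipsing the alkene, C9 on the other face), giving the trans ring fusion and 7R; the C6 radical should take up oxygen on the same outer face (syn addition across the E-alkene, 6R), and hydroperoxide 33 is reduced by PPh3 (radical cyclisation–oxygenation of a halo acetal).

Step 20
Reactants: 34 methyl lactol ether of the trans-fused bicycle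
Product: 35 lactol (C12 hemiacetal as both epimers) with free C6 hydroxyl and C11=C13 methylene
Conditions: AcOH/THF/H2O, rt
Reagents that add atoms: water, O
Why: Acid hydrolysis of an allylic mixed acetal is fast under conditions mild enough for the glycidic ester and unlikely to cause acyl migration.

Step 21
Reactants: 35 lactol with free C6 hydroxyl and C11=C13 methylene
Product: 36 (3aR,4R,5R,6S,9Z,11aR)-4-hydroxy-6,10-dimethyl-3-methylidene-2,8-dioxo-2,3,3a,4,5,6,7,8,11,11a-decahydrocyclodeca[b]furan-5-yl (2S,3S)-2,3-dimethyloxirane-2-carboxylate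
Conditions: MnO2 (activated), CH2Cl2, rt
Reagents that add atoms: none
Why: MnO2 oxidises the allylic lactol to the α-methylene lactone and leaves the non-allylic C6 alcohol, so the Michael acceptor appears only in the last step.

## Compound list

1 | ethyl (3S)-4-chloro-3-hydroxybutanoate | ClC[C@@H](O)CC(=O)OCC | starting material
2 | isopropenylmagnesium bromide | CC(=C)[Mg]Br | starting material
3 | ethyl 2-[(2S)-oxiran-2-yl]acetate | C1O[C@H]1CC(=O)OCC | intermediate
4 | ethyl (3R)-3-hydroxy-5-methylhex-5-enoate | C=C(C)C[C@@H](O)CC(=O)OCC | intermediate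
5 | ethyl (3R)-3-[(tert-butyldimethylsilyl)oxy]-5-methylhex-5-enoate | C=C(C)C[C@@H](O[Si](C)(C)C(C)(C)C)CC(=O)OCC | intermediate
6 | (3R)-3-[(tert-butyldimethylsilyl)oxy]-N-methoxy-N,5-dimethylhex-5-enamide | C=C(C)C[C@@H](O[Si](C)(C)C(C)(C)C)CC(=O)N(C)OC | intermediate
7 | vinylmagnesium bromide | C=C[Mg]Br | starting material
8 | (5R)-5-[(tert-butyldimethylsilyl)oxy]-7-methylocta-1,7-dien-3-one | C=C(C)C[C@@H](O[Si](C)(C)C(C)(C)C)CC(=O)C=C | intermediate
9 | (5R)-5-[(tert-butyldimethylsilyl)oxy]-3-methylcyclohex-2-en-1-one | O=C1C=C(C)C[C@@H](O[Si](C)(C)C(C)(C)C)C1 | intermediate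
10 | formaldehyde (monomer from paraformaldehyde) | C=O | starting material
11 | lithium dienolate of 9 (enolate towards C6 of the enone, ring alkene kept) | [Li+].[O-]C1=C[C@H](O[Si](C)(C)C(C)(C)C)CC(C)=C1 | intermediate
12 | (5R,6S)-5-[(tert-butyldimethylsilyl)oxy]-6-(hydroxymethyl)-3-methylcyclohex-2-en-1-one | O=C1C=C(C)C[C@@H](O[Si](C)(C)C(C)(C)C)[C@@H]1CO | intermediate
13 | (E)-1-bromoprop-1-ene | C/C=C/Br | starting material
14 | (E)-prop-1-enyllithium | C/C=C/[Li] | intermediate
15 | (1R,5R,6S)-5-[(tert-butyldimethylsilyl)oxy]-6-(hydroxymethyl)-3-methyl-1-[(E)-prop-1-enyl]cyclohex-2-en-1-ol | C/C=C/[C@@]1(O)C=C(C)C[C@@H](O[Si](C)(C)C(C)(C)C)[C@@H]1CO | intermediate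
16 | (1S,2R,6R)-6-[(tert-butyldimethylsilyl)oxy]-2-hydroxy-4-methyl-2-[(E)-prop-1-enyl]cyclohex-3-ene-1-carbaldehyde | C/C=C/[C@@]1(O)C=C(C)C[C@@H](O[Si](C)(C)C(C)(C)C)[C@@H]1C=O | intermediate
17 | iodoform | IC(I)I | starting material
18 | (1R,5R,6S)-5-[(tert-butyldimethylsilyl)oxy]-6-[(E)-2-iodoethenyl]-3-methyl-1-[(E)-prop-1-enyl]cyclohex-2-en-1-ol | C/C=C/[C@@]1(O)C=C(C)C[C@@H](O[Si](C)(C)C(C)(C)C)[C@@H]1/C=C/I | intermediate
19 | (1R,5R,6S)-5-[(tert-butyldimethylsilyl)oxy]-6-[(E)-2-(4-methoxybenzyloxy)ethenyl]-3-methyl-1-[(E)-prop-1-enyl]cyclohex-2-en-1-ol | C/C=C/[C@@]1(O)C=C(C)C[C@@H](O[Si](C)(C)C(C)(C)C)[C@@H]1/C=C/OCc2ccc(OC)cc2 | intermediate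
20 | potassium alkoxide of 19 | C/C=C/[C@@]1([O-])C=C(C)C[C@@H](O[Si](C)(C)C(C)(C)C)[C@@H]1/C=C/OCc2ccc(OC)cc2.[K+] | intermediate
21 | potassium enolate of 22 (C2–O−, C2=C3 with C1 and C4 trans) | C1/C(C)=C\C([O-])=C\[C@H](C)[C@@H](OCc2ccc(OC)cc2)/C=C/[C@@H]1O[Si](C)(C)C(C)(C)C.[K+] | intermediate
22 | (2Z,5R,6E,8R,9S)-5-[(tert-butyldimethylsilyl)oxy]-8-(4-methoxybenzyloxy)-3,9-dimethylcyclodeca-2,6-dien-1-one | C1/C(C)=C\C(=O)C[C@H](C)[C@@H](OCc2ccc(OC)cc2)/C=C/[C@@H]1O[Si](C)(C)C(C)(C)C | intermediate
23 | (2Z,5R,6E,8R,9S)-5-[(tert-butyldimethylsilyl)oxy]-8-hydroxy-3,9-dimethylcyclodeca-2,6-dien-1-one | C1/C(C)=C\C(=O)C[C@H](C)[C@@H](O)/C=C/[C@@H]1O[Si](C)(C)C(C)(C)C | intermediate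
24 | methyl angelate (methyl (Z)-2-methylbut-2-enoate) | C/C=C(/C)C(=O)OC | starting material
25 | (Z)-2-methylbut-2-en-1-ol | C/C=C(/C)CO | intermediate
26 | [(2R,3S)-2,3-dimethyloxiran-2-yl]methanol | OC[C@@]1(C)O[C@H]1C | intermediate
27 | (2S,3S)-2,3-dimethyloxirane-2-carboxylic acid | OC(=O)[C@@]1(C)O[C@H]1C | intermediate
28 | mixed anhydride of 27 with 2,4,6-trichlorobenzoic acid | O=C(OC(=O)c1c(Cl)cc(Cl)cc1Cl)[C@@]2(C)O[C@H]2C | intermediate
29 | (2Z,5R,6E,8R,9S)-5-[(tert-butyldimethylsilyl)oxy]-3,9-dimethyl-1-oxocyclodeca-2,6-dien-8-yl (2S,3S)-2,3-dimethyloxirane-2-carboxylate | C1/C(C)=C\C(=O)C[C@H](C)[C@@H](OC(=O)[C@@]2(C)O[C@H]2C)/C=C/[C@@H]1O[Si](C)(C)C(C)(C)C | intermediate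
30 | (2Z,5R,6E,8R,9S)-5-hydroxy-3,9-dimethyl-1-oxocyclodeca-2,6-dien-8-yl (2S,3S)-2,3-dimethyloxirane-2-carboxylate | C1/C(C)=C\C(=O)C[C@H](C)[C@@H](OC(=O)[C@@]2(C)O[C@H]2C)/C=C/[C@@H]1O | intermediate
31 | methoxyallene (1-methoxypropa-1,2-diene) | COC=C=C | starting material
32 | O8 (2-iodoprop-2-enyl) methyl acetal of 30 (both acetal epimers) | C1/C(C)=C\C(=O)C[C@H](C)[C@@H](OC(=O)[C@@]2(C)O[C@H]2C)/C=C/[C@@H]1OC(OC)C(I)=C | intermediate
33 | C6 hydroperoxide of the cyclised methyl lactol ether | C=C1C(OC)O[C@@H]2C/C(C)=C\C(=O)C[C@H](C)[C@@H](OC(=O)[C@@]3(C)O[C@H]3C)[C@H](OO)[C@@H]12 | intermediate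
34 | methyl lactol ether of 36 (C12 acetal, both epimers; 6R hydroxyl) | C=C1C(OC)O[C@@H]2C/C(C)=C\C(=O)C[C@H](C)[C@@H](OC(=O)[C@@]3(C)O[C@H]3C)[C@H](O)[C@@H]12 | intermediate
35 | lactol of 36 (C12 hemiacetal, both epimers) | C=C1C(O)O[C@@H]2C/C(C)=C\C(=O)C[C@H](C)[C@@H](OC(=O)[C@@]3(C)O[C@H]3C)[C@H](O)[C@@H]12 | intermediate
36 | (3aR,4R,5R,6S,9Z,11aR)-4-hydroxy-6,10-dimethyl-3-methylidene-2,8-dioxo-2,3,3a,4,5,6,7,8,11,11a-decahydrocyclodeca[b]furan-5-yl (2S,3S)-2,3-dimethyloxirane-2-carboxylate | C=C1C(=O)O[C@@H]2C/C(C)=C\C(=O)C[C@H](C)[C@@H](OC(=O)[C@@]3(C)O[C@H]3C)[C@H](O)[C@@H]12 | target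

## Step count and least certain steps

Total: 21 steps. Longest linear sequence: 18 steps (steps 1–12 and 16–21); steps 13–15 form a three-step branch that joins at step 16.

**Step 11 (key step).** The most likely failure is competition from base-driven processes on the product side. Excess alkoxide or hydride may γ-deprotonate the new enone, which would lead to double-bond migration or vinylogous loss of the O8 silyloxy group. A minor boat pathway would erode the C4/C5 configuration. The fallback removes free base altogether. Compound 19 is silylated (TMSCl, imidazole) to its trimethylsilyl ether F1. F1 is rearranged thermally in a neutral siloxy-Cope reaction (xylene, sealed tube, about 200 °C) through the same chair to the ten-membered trimethylsilyl dienol ether F2. Mild hydrolysis (AcOH/THF/H2O) then returns the route to 22.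

**Step 9.** β-Hydroxy aldehyde 16 has a tertiary, doubly allylic carbinol next to an enolisable centre. Chromium salts acting as Lewis acids may cause loss of water or ionisation, and retro-aldol ring opening or epimerisation at C7 is possible. The fallback masks the hydroxyls before the aldehyde is made. Diol 15 is converted (TMSCl, imidazole) into the bis(trimethylsilyl) ether F3. Swern oxidation, which oxidises primary silyl ethers directly, gives the O-silylated aldehyde F4. Takai olefination gives the O-silylated vinyl iodide F5, and K2CO3 in methanol frees the tertiary alcohol, rejoining at 18.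

**Step 10.** The coupling runs at 80 °C with carbonate on a substrate that carries a free tertiary allylic alcohol. Slow C–O bond formation would leave time for protodeiodination or base-induced decomposition. The fallback changes the coupling partner and works at room temperature. Aldehyde 16 is olefinated with Cl2CHB(pin), CrCl2 and LiI to the E-alkenyl pinacol boronate F6. F6 is coupled oxidatively with 4-methoxybenzyl alcohol (Cu(OAc)2, Et3N, air, rt; Chan–Lam-type coupling with retention of geometry), rejoining at 19.

**Step 18.** Two processes may interfere: the C8 hydroxyl may be held in a transannular hemiketal with the C2 ketone, and the iodonium source may attack the strained E-alkene and start transannular reactions. The fallback avoids any electrophilic halogen. Alcohol 30 is transacetalised with 2-bromo-3,3-dimethoxyprop-1-ene (pyridinium p-toluenesulfonate, toluene, removal of methanol) to the 2-bromoallyl methyl acetal F7. F7 then undergoes the same radical cyclisation–oxygenation (Bu3SnH, azobisisobutyronitrile, air, 80 °C; then PPh3), rejoining at 34.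

**Step 19.** Three things may go wrong:
- the vinyl radical may be reduced or oxygenated before it cyclises;
- oxygen may be taken up on the wrong face at C6 once the ring relaxes;
- the C6 radical may add across the ring to the enone.

The fallback sets the C6 oxygen before the C–C bond is formed. Alcohol 30 is epoxidised under hydroxyl direction (VO(acac)2, t-BuOOH) on the outer face to the 6,7-epoxide F8. F8 is transacetalised with 3,3-dimethoxyprop-1-yne to the propargylic methyl acetal F9. Titanocene monochloride (trivalent titanium, from Cp2TiCl2 and Zn) opens the epoxide to the C7 radical, which closes 5-exo-dig onto the alkyne and is reduced, rejoining at 34 with the C6 oxygen already in place.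

## Further compounds

F1 | step 11 | trimethylsilyl ether of 19 | C/C=C/[C@@]1(O[Si](C)(C)C)C=C(C)C[C@@H](O[Si](C)(C)C(C)(C)C)[C@@H]1/C=C/OCc2ccc(OC)cc2
F2 | step 11 | ten-membered trimethylsilyl dienol ether of 22 | C1/C(C)=C\C(O[Si](C)(C)C)=C\[C@H](C)[C@@H](OCc2ccc(OC)cc2)/C=C/[C@@H]1O[Si](C)(C)C(C)(C)C
F3 | step 9 | bis(trimethylsilyl) ether of 15 | C/C=C/[C@@]1(O[Si](C)(C)C)C=C(C)C[C@@H](O[Si](C)(C)C(C)(C)C)[C@@H]1CO[Si](C)(C)C
F4 | step 9 | O-trimethylsilyl ether of aldehyde 16 | C/C=C/[C@@]1(O[Si](C)(C)C)C=C(C)C[C@@H](O[Si](C)(C)C(C)(C)C)[C@@H]1C=O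
F5 | step 9 | O-trimethylsilyl ether of vinyl iodide 18 | C/C=C/[C@@]1(O[Si](C)(C)C)C=C(C)C[C@@H](O[Si](C)(C)C(C)(C)C)[C@@H]1/C=C/I
F6 | step 10 | E-alkenyl pinacol boronate corresponding to 18 | C/C=C/[C@@]1(O)C=C(C)C[C@@H](O[Si](C)(C)C(C)(C)C)[C@@H]1/C=C/B2OC(C)(C)C(C)(C)O2
F7 | step 18 | O8 (2-bromoprop-2-enyl) methyl acetal of 30 | C1/C(C)=C\C(=O)C[C@H](C)[C@@H](OC(=O)[C@@]2(C)O[C@H]2C)/C=C/[C@@H]1OC(OC)C(Br)=C
F8 | step 19 | 6,7-epoxide of 30 | C1/C(C)=C\C(=O)C[C@H](C)[C@@H](OC(=O)[C@@]3(C)O[C@H]3C)[C@@H]2O[C@H]2[C@@H]1O
F9 | step 19 | O8 prop-2-ynyl methyl acetal of F8 | C1/C(C)=C\C(=O)C[C@H](C)[C@@H](OC(=O)[C@@]3(C)O[C@H]3C)[C@@H]2O[C@H]2[C@@H]1OC(OC)C#C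
A1 | alternative 1 | open-chain aldoxime with lactone and 1,1-disubstituted alkene | C1C(=O)O[C@H](CC(C)=C)[C@H]1[C@@H](O[Si](C)(C)C(C)(C)C)[C@H](OCc2ccc(OC)cc2)[C@@H](C)CC=NO
A2 | alternative 1 | ten-membered carbocycle bridged by the isoxazoline | C1C(=O)O[C@@H]2C[C@]3(C)CC(=NO3)C[C@H](C)[C@@H](OCc4ccc(OC)cc4)[C@H](O[Si](C)(C)C(C)(C)C)[C@@H]12
A3 | alternative 2 | acyclic C5,C6-dialdehyde | O=C[C@@H](C)CC1(OCCO1)/C=C(C)\C[C@@H](O[Si](CC)(CC)CC)[C@@H](C=O)C(=C)CO[Si](CC)(CC)CC
A4 | alternative 2 | ten-membered C5,C6-diol | CC[Si](CC)(CC)O[C@@H]1C/C(C)=C\C2(OCCO2)C[C@H](C)[C@@H](O)[C@H](O)[C@H]1C(=C)CO[Si](CC)(CC)CC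
A5 | alternative 3 | eight-membered enoate lactone with propenyl group on C6 | CC=CC1OC(=O)/C=C(C)\C[C@@H](O[Si](CC)(CC)CC)[C@@H]1C(=C)CO[Si](CC)(CC)CC
A6 | alternative 3 | ten-membered Z-enone with cis C5=C6 alkene | CC[Si](CC)(CC)O[C@@H]1C/C(C)=C\C(=O)C[C@H](C)/C=C\[C@H]1C(=C)CO[Si](CC)(CC)CC
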